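**Retrosynthetic overview**
1. The C3–O ester bond is made last but one (Yamaguchi coupling of the trienoic acid with the core alcohol); global desilylation ends the route.
2. Core: C7=C11 comes from an aldol condensation with silyl-protected hydroxyacetone; the C9 oxygen comes from oxidation of the regiodefined enolate delivered by dissolving-metal reduction of a bicyclic enedione, which also sets 10α-H and 3α-OH.
3. The enedione (ring A) arises by a semipinacol ring expansion, a 1,2-shift of the quaternary carbon in a vinyl carbinol, which converts the cyclopentanone of the Hajos–Parrish ketone into the 4,5-dimethylcyclohexanone.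
4. Ring order: cyclopentane (bought) → ring B (proline Robinson annulation, sets C5) → ring A (ring expansion of the five-membered ring).
5. Acid: hept-1-yne → E-iodoalkene → enyne → zirconium-catalysed carboalumination and Pd coupling with an iodoacrylate.

Assumptions and conventions: decalin carbons carry eremophilane numbers (ring A = C1–C5, C10; ring B = C5–C10; C14 on C5, C15 on C4, C11–C13 on C7) and β is the face of the C5 methyl; 1-(tert-butyldimethylsilyloxy)propan-2-one is bought as such and counted as hydroxyacetone (five non-hydrogen atoms) carrying a silyl protecting group.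

Step 1
Reactants: 1 2-methylcyclopentane-1,3-dione; 2 but-3-en-2-one
Product: 3 2-methyl-2-(3-oxobutyl)cyclopentane-1,3-dione
Conditions: H2O, AcOH (cat.), 70 °C
Reagents that add atoms: none
Why: Michael addition of the doubly activated dione carbon to the enone; no stereocentre is formed.

Step 2
Reactants: 3 2-methyl-2-(3-oxobutyl)cyclopentane-1,3-dione
Product: 5 (7aS)-7a-methyl-2,3,7,7a-tetrahydro-1H-indene-1,5(6H)-dione, via Hajos ketol 4 (not isolated)
Conditions: (S)-proline (3 mol%), DMF, 20 °C; then H2SO4 (cat.), 95 °C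
Reagents that add atoms: none
Why: Hajos–Parrish–Eder–Sauer–Wiechert reaction, in which the proline enamine of the side-chain ketone attacks one enantiotopic ring carbonyl through the acid-organised transition state and so sets the quaternary centre (7aS, ee raised to >99% by recrystallisation) before acid dehydrates the ketol.

Step 3
Reactants: 5 (7aS)-7a-methyl-2,3,7,7a-tetrahydro-1H-indene-1,5(6H)-dione; 6 vinylmagnesium bromide
Product: 7 (1R,7aS)-1-ethenyl-1-hydroxy-7a-methyl-1,2,3,6,7,7a-hexahydro-5H-inden-5-one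
Conditions: LaCl3·2LiCl (0.3 equiv), THF, −78 °C; aq. NH4Cl
Reagents that add atoms: none
Why: Lanthanide-promoted Grignard 1,2-addition to the non-conjugated cyclopentanone, the more electrophilic carbonyl (same site selectivity as NaBH4 on 5), from the face anti to the angular methyl; this carbinol centre is erased in step 4.

Step 4
Reactants: 7 (1R,7aS)-1-ethenyl-1-hydroxy-7a-methyl-1,2,3,6,7,7a-hexahydro-5H-inden-5-one
Product: 8 (4aR,5R)-4a,5-dimethyl-4,4a,7,8-tetrahydronaphthalene-2,6(3H,5H)-dione
Conditions: C36H52CoN2O2 {[N,N′-bis(3,5-di-tert-butylsalicylidene)cyclohexane-1,2-diaminato]cobalt} (5 mol%), N-fluoro-2,4,6-trimethylpyridinium tetrafluoroborate (1.2 equiv), PhSiH3 (1.2 equiv), PhCF3, 0 °C → rt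
Reagents that add atoms: none
Why: Proposed new method: a trivalent cobalt hydride (from the divalent cobalt salen complex, the N-fluoropyridinium oxidant and PhSiH3) transfers a hydrogen atom to the terminal vinyl carbon, the secondary radical is captured and oxidised to a tetravalent alkylcobalt, and the antiperiplanar ring bond to the quaternary carbon migrates as cobalt leaves, so the vinylcyclopentanol expands to the 2-methylcyclohexanone with the new methyl exo (rotamer with CH2 syn to OH, giving 4R, which is also the equatorial, base-equilibratable epimer), while the hindered electron-poor enone is not a hydrogen-atom acceptor; the closest known reaction type is the cobalt-salen hydrogen-atom-transfer radical–polar crossover semipinacol rearrangement of 1,1-disubstituted tertiary allylic alcohols and alkenylcyclobutanols, not yet shown for a monosubstituted vinyl carbinol on an unstrained ring with a migrating quaternary carbon.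

Step 5
Reactants: 8 (4aR,5R)-4a,5-dimethyl-4,4a,7,8-tetrahydronaphthalene-2,6(3H,5H)-dione
Product: 9 (4aS,5R,6R,8aS)-4a,5-dimethyl-2,6-bis(trimethylsilyloxy)-3,4,4a,5,6,7,8,8a-octahydronaphthalene
Conditions: Li (6 equiv), t-BuOH (2 equiv), NH3/THF, −78 °C; isoprene; then TMSCl, Et3N, THF, −78 → 0 °C
Reagents that add atoms: chlorotrimethylsilane, C[Si](C)(C)Cl
Why: Dissolving-metal reduction, in which the enone gives the regiodefined C8–C9 lithium enolate with axial protonation at C10 (trans ring fusion, 10α-H) and the C3 ketone is reduced under thermodynamic control to the equatorial 3α-alkoxide (hydride reagents would attack equatorially because of the syn-axial C5 methyl; compare friedelin to friedelan-3α-ol), both oxygens then being silylated.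

Step 6
Reactants: 9 (4aS,5R,6R,8aS)-4a,5-dimethyl-2,6-bis(trimethylsilyloxy)-3,4,4a,5,6,7,8,8a-octahydronaphthalene
Product: 12 (1S,4aR,5R,6R,8aR)-1-(tert-butyldimethylsilyloxy)-4a,5-dimethyl-6-(trimethylsilyloxy)octahydronaphthalen-2(1H)-one, via lithium enolate 10 (not isolated), via lithium alkoxide 11 (not isolated)
Conditions: MeLi (1.05 equiv), THF, 0 °C; 3-phenyl-2-(phenylsulfonyl)oxaziridine, −78 °C; then TBSOTf, −78 → 0 °C
Reagents that add atoms: 3-phenyl-2-(phenylsulfonyl)oxaziridine, O=S(=O)(c1ccccc1)N1OC1c1ccccc1; tert-butyldimethylsilyl trifluoromethanesulfonate, CC(C)(C)[Si](C)(C)OS(=O)(=O)C(F)(F)F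
Why: MeLi cleaves only the silyl enol ether and regenerates the same regiodefined enolate, which the N-sulfonyloxaziridine hydroxylates (Davis oxidation) on the α face, anti to the syn-axial C5 methyl, to give the equatorial 9α-alkoxide that is capped in the flask as the TBS ether.

Step 7
Reactants: 12 (1S,4aR,5R,6R,8aR)-1-(tert-butyldimethylsilyloxy)-4a,5-dimethyl-6-(trimethylsilyloxy)octahydronaphthalen-2(1H)-one; 13 1-(tert-butyldimethylsilyloxy)propan-2-one
Product: 17 (1S,4aR,5R,6R,8aR)-1-(tert-butyldimethylsilyloxy)-3-[(E)-1-(tert-butyldimethylsilyloxy)propan-2-ylidene]-6-hydroxy-4a,5-dimethyloctahydronaphthalen-2(1H)-one, via lithium aldolate 14 (not isolated), via tertiary acetate 15 (not isolated), via trimethylsilyl ether 16 (not isolated)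
Conditions: LiN(i-Pr)2 (1.1 equiv), THF, −78 °C; 13; Ac2O, −78 → 0 °C; DBU, 0 °C → rt; then citric acid, MeOH, rt
Reagents that add atoms: none
Why: Directed aldol addition of the C7 lithium enolate (C9 is blocked by its silyloxy group) to the activated α-silyloxy ketone, acetylation in the flask and E1cB elimination give the tetrasubstituted enone, E expected as the major isomer because the larger silyloxymethyl group avoids the carbonyl side (as the β-substituent does in 2-alkylidenecyclohexanones) with the minor Z isomer removed by chromatography, and mild acidic methanolysis then frees only the C3 hydroxyl.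

Step 8
Reactants: 18 hept-1-yne
Product: 19 (E)-1-iodohept-1-ene
Conditions: Cp2Zr(H)Cl, THF, rt; then I2, 0 °C
Reagents that add atoms: iodine, II
Why: Hydrozirconation (syn, zirconium at the terminal carbon) followed by iodinolysis with retention gives the E alkenyl iodide.

Step 9
Reactants: 19 (E)-1-iodohept-1-ene; 20 ethynylmagnesium bromide
Product: 21 (E)-non-3-en-1-yne
Conditions: 20, ZnBr2, THF, 0 °C; then 19, Pd(PPh3)4 (5 mol%), rt
Reagents that add atoms: none
Why: Negishi alkynyl–alkenyl cross-coupling of the ethynylzinc reagent, with retention of the E geometry.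

Step 10
Reactants: 21 (E)-non-3-en-1-yne; 22 ethyl (E)-3-iodoprop-2-enoate
Product: 24 ethyl (2E,4E,6E)-5-methyldodeca-2,4,6-trienoate, via dienylalane 23 (not isolated)
Conditions: Me3Al (2 equiv), Cp2ZrCl2 (0.25 equiv), CH2Cl2, 0 °C → rt; then 22, Pd(PPh3)4 (5 mol%), ZnCl2 (10 mol%), THF, rt
Reagents that add atoms: trimethylaluminium, C[Al](C)C
Why: Negishi zirconium-catalysed syn-carboalumination (methyl to the internal carbon, aluminium terminal) fixes the trisubstituted 4E alkene, and the Pd-catalysed alkenyl–alkenyl coupling proceeds with retention at both partners.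

Step 11
Reactants: 24 ethyl (2E,4E,6E)-5-methyldodeca-2,4,6-trienoate
Product: 25 (2E,4E,6E)-5-methyldodeca-2,4,6-trienoic acid
Conditions: LiOH, THF/MeOH/H2O, rt; then dilute HCl to pH 3
Reagents that add atoms: lithium hydroxide, [Li+].[OH-]
Why: Saponification of the ethyl ester, with no stereochemical change.

Step 12
Reactants: 17 (1S,4aR,5R,6R,8aR)-1-(tert-butyldimethylsilyloxy)-3-[(E)-1-(tert-butyldimethylsilyloxy)propan-2-ylidene]-6-hydroxy-4a,5-dimethyloctahydronaphthalen-2(1H)-one; 25 (2E,4E,6E)-5-methyldodeca-2,4,6-trienoic acid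
Product: 27 (1R,2R,4aR,5S,8aR)-5-(tert-butyldimethylsilyloxy)-7-[(E)-1-(tert-butyldimethylsilyloxy)propan-2-ylidene]-1,8a-dimethyl-6-oxodecahydronaphthalen-2-yl (2E,4E,6E)-5-methyldodeca-2,4,6-trienoate, via mixed anhydride 26 (not isolated)
Conditions: 25, 2,4,6-trichlorobenzoyl chloride, Et3N, toluene, rt; then 17, DMAP, rt
Reagents that add atoms: none
Why: Yamaguchi esterification of the only free hydroxyl (equatorial C3–OH), with retention at C3.

Step 13
Reactants: 27 (1R,2R,4aR,5S,8aR)-5-(tert-butyldimethylsilyloxy)-7-[(E)-1-(tert-butyldimethylsilyloxy)propan-2-ylidene]-1,8a-dimethyl-6-oxodecahydronaphthalen-2-yl (2E,4E,6E)-5-methyldodeca-2,4,6-trienoate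
Product: 28 (1R,2R,4aR,5S,8aR)-5-hydroxy-7-[(E)-1-hydroxypropan-2-ylidene]-1,8a-dimethyl-6-oxodecahydronaphthalen-2-yl (2E,4E,6E)-5-methyldodeca-2,4,6-trienoate
Conditions: HF·pyridine, pyridine, THF, 0 °C → rt
Reagents that add atoms: none
Why: Fluoride cleavage of both silyl ethers under buffered acidic conditions that leave the α-ketol, the enone and the trienoate untouched.

**Compound list**
1 | 2-methylcyclopentane-1,3-dione | CC1C(=O)CCC1=O | starting material
2 | but-3-en-2-one | CC(=O)C=C | starting material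
3 | 2-methyl-2-(3-oxobutyl)cyclopentane-1,3-dione | CC(=O)CCC1(C)C(=O)CCC1=O | intermediate
4 | (3aS,7aS)-3a-hydroxy-7a-methylhexahydro-1H-indene-1,5(6H)-dione (Hajos ketol) | C[C@]12CCC(=O)C[C@@]1(O)CCC2=O | intermediate
5 | (7aS)-7a-methyl-2,3,7,7a-tetrahydro-1H-indene-1,5(6H)-dione | C[C@]12CCC(=O)C=C1CCC2=O | intermediate
6 | vinylmagnesium bromide | C=C[Mg]Br | starting material
7 | (1R,7aS)-1-ethenyl-1-hydroxy-7a-methyl-1,2,3,6,7,7a-hexahydro-5H-inden-5-one | C[C@]12CCC(=O)C=C1CC[C@@]2(O)C=C | intermediate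
8 | (4aR,5R)-4a,5-dimethyl-4,4a,7,8-tetrahydronaphthalene-2,6(3H,5H)-dione (4β,5β-dimethyl, C9=C10, 3,8-dione) | C[C@H]1C(=O)CCC2=CC(=O)CC[C@]12C | intermediate
9 | (4aS,5R,6R,8aS)-4a,5-dimethyl-2,6-bis(trimethylsilyloxy)-3,4,4a,5,6,7,8,8a-octahydronaphthalene (3α-OTMS, 10α-H, C8=C9 enol ether) | C[C@H]1[C@H](O[Si](C)(C)C)CC[C@H]2C=C(O[Si](C)(C)C)CC[C@]12C | intermediate
10 | lithium enolate of the C8 ketone (C8=C9, 3α-OTMS, 10α-H) | C[C@H]1[C@H](O[Si](C)(C)C)CC[C@H]2C=C(O[Li])CC[C@]12C | intermediate
11 | lithium alkoxide of the 9α-hydroxy-8-ketone (3α-OTMS) | C[C@H]1[C@H](O[Si](C)(C)C)CC[C@H]2[C@H](O[Li])C(=O)CC[C@]12C | intermediate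
12 | (1S,4aR,5R,6R,8aR)-1-(tert-butyldimethylsilyloxy)-4a,5-dimethyl-6-(trimethylsilyloxy)octahydronaphthalen-2(1H)-one (9α-OTBS, 3α-OTMS, 8-one) | C[C@H]1[C@H](O[Si](C)(C)C)CC[C@H]2[C@H](O[Si](C)(C)C(C)(C)C)C(=O)CC[C@]12C | intermediate
13 | 1-(tert-butyldimethylsilyloxy)propan-2-one | CC(=O)CO[Si](C)(C)C(C)(C)C | starting material
14 | lithium aldolate at C7/C11 (diastereomer mixture at C7 and C11) | C[C@H]1[C@H](O[Si](C)(C)C)CC[C@H]2[C@H](O[Si](C)(C)C(C)(C)C)C(=O)C(C(C)(O[Li])CO[Si](C)(C)C(C)(C)C)C[C@]12C | intermediate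
15 | tertiary C11 acetate of the aldol (diastereomer mixture) | C[C@H]1[C@H](O[Si](C)(C)C)CC[C@H]2[C@H](O[Si](C)(C)C(C)(C)C)C(=O)C(C(C)(OC(C)=O)CO[Si](C)(C)C(C)(C)C)C[C@]12C | intermediate
16 | 3α-trimethylsilyl ether of 17 (E enone) | C[C@H]1[C@H](O[Si](C)(C)C)CC[C@H]2[C@H](O[Si](C)(C)C(C)(C)C)C(=O)/C(=C(\C)CO[Si](C)(C)C(C)(C)C)C[C@]12C | intermediate
17 | (1S,4aR,5R,6R,8aR)-1-(tert-butyldimethylsilyloxy)-3-[(E)-1-(tert-butyldimethylsilyloxy)propan-2-ylidene]-6-hydroxy-4a,5-dimethyloctahydronaphthalen-2(1H)-one | C[C@H]1[C@H](O)CC[C@H]2[C@H](O[Si](C)(C)C(C)(C)C)C(=O)/C(=C(\C)CO[Si](C)(C)C(C)(C)C)C[C@]12C | intermediate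
18 | hept-1-yne | CCCCCC#C | starting material
19 | (E)-1-iodohept-1-ene | CCCCC/C=C/I | intermediate
20 | ethynylmagnesium bromide | C#C[Mg]Br | starting material
21 | (E)-non-3-en-1-yne | CCCCC/C=C/C#C | intermediate
22 | ethyl (E)-3-iodoprop-2-enoate | CCOC(=O)/C=C/I | starting material
23 | dimethyl[(1E,3E)-2-methylnona-1,3-dien-1-yl]alumane | CCCCC/C=C/C(C)=C/[Al](C)C | intermediate
24 | ethyl (2E,4E,6E)-5-methyldodeca-2,4,6-trienoate | CCCCC/C=C/C(C)=C/C=C/C(=O)OCC | intermediate
25 | (2E,4E,6E)-5-methyldodeca-2,4,6-trienoic acid | CCCCC/C=C/C(C)=C/C=C/C(=O)O | intermediate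
26 | (2E,4E,6E)-5-methyldodeca-2,4,6-trienoic 2,4,6-trichlorobenzoic anhydride | CCCCC/C=C/C(C)=C/C=C/C(=O)OC(=O)c1c(Cl)cc(Cl)cc1Cl | intermediate
27 | (1R,2R,4aR,5S,8aR)-5-(tert-butyldimethylsilyloxy)-7-[(E)-1-(tert-butyldimethylsilyloxy)propan-2-ylidene]-1,8a-dimethyl-6-oxodecahydronaphthalen-2-yl (2E,4E,6E)-5-methyldodeca-2,4,6-trienoate | CCCCC/C=C/C(C)=C/C=C/C(=O)O[C@@H]1CC[C@H]2[C@H](O[Si](C)(C)C(C)(C)C)C(=O)/C(=C(\C)CO[Si](C)(C)C(C)(C)C)C[C@]2(C)[C@H]1C | intermediate
28 | (1R,2R,4aR,5S,8aR)-5-hydroxy-7-[(E)-1-hydroxypropan-2-ylidene]-1,8a-dimethyl-6-oxodecahydronaphthalen-2-yl (2E,4E,6E)-5-methyldodeca-2,4,6-trienoate | CCCCC/C=C/C(C)=C/C=C/C(=O)O[C@@H]1CC[C@H]2[C@H](O)C(=O)/C(=C(\C)CO)C[C@]2(C)[C@H]1C | target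

**Totals**
Total steps: 13. Longest linear sequence: 9 (steps 1–7, 12, 13).

**Three steps most likely to fail, with fallbacks**

The new ring expansion of step 4 may give the spiro-epoxide (attack of the hydroxyl instead of the 1,2-shift) or the wrong migrating carbon. The fallback uses known selenium chemistry and sets out from 5. 1-Lithio-1-(phenylselanyl)ethane (from 1,1-bis(phenylselanyl)ethane and n-BuLi, THF, −78 °C) adds to the cyclopentanone carbonyl to give the β-hydroxy selenide, 1-hydroxy-7a-methyl-1-[1-(phenylselanyl)ethyl]-1,2,3,6,7,7a-hexahydro-5H-inden-5-one F1. AgBF4 on Al2O3 in CH2Cl2 then brings about the established one-carbon ring enlargement of β-hydroxy selenides, with migration of the more substituted ring carbon. This returns to the route at 8; the C4 epimers can be equilibrated with DBU if needed.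

The one-pot enolate hydroxylation and silylation of step 6 may suffer from addition of the lithium enolate to the sulfonimine by-product or from partial loss of the C3 trimethylsilyl ether. The fallback sets out from 9 and replaces the enolate oxidation by a peracid oxidation of a silyl enol ether. MeLi followed by TBSCl/HMPA gives the tert-butyldimethylsilyl enol ether, 2-(tert-butyldimethylsilyloxy)-4a,5-dimethyl-6-(trimethylsilyloxy)-3,4,4a,5,6,7,8,8a-octahydronaphthalene F2. Rubottom oxidation (mCPBA, NaHCO3, CH2Cl2, −20 °C; α-face epoxidation, then 1,4-silyl shift) comes back to the route at 12.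

The aldol condensation of step 7 has a ketone as electrophile and forms a tetrasubstituted alkene, so retro-aldol loss and a poor E/Z ratio are the main risks. The fallback sets out from 12 and fixes the geometry thermodynamically at the aldehyde oxidation level.
- The same LiN(i-Pr)2/Ac2O/DBU protocol with 1,1-dimethoxypropan-2-one gives the dimethyl acetal, 1-(tert-butyldimethylsilyloxy)-3-(1,1-dimethoxypropan-2-ylidene)-4a,5-dimethyl-6-(trimethylsilyloxy)octahydronaphthalen-2(1H)-one F3, as an isomer mixture.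
- Oxalic acid in wet THF with a trace of I2 cleaves the acetal and the trimethylsilyl ether and equilibrates the ene-dicarbonyl to the trans isomer, (E)-2-[1-(tert-butyldimethylsilyloxy)-6-hydroxy-4a,5-dimethyl-2-oxooctahydronaphthalen-3(2H)-ylidene]propanal F4. The cis arrangement of the two carbonyls is disfavoured, as in 2-ene-1,4-dicarbonyl compounds generally.
- NaBH4 in MeOH/CH2Cl2 at −78 °C reduces only the aldehyde and gives the diol, 1-(tert-butyldimethylsilyloxy)-6-hydroxy-3-[(E)-1-hydroxypropan-2-ylidene]-4a,5-dimethyloctahydronaphthalen-2(1H)-one F5.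
- TBSCl/imidazole silylates the primary allylic hydroxyl selectively and comes back to the route at 17.

Further compounds
F1 | step 4 | 1-hydroxy-7a-methyl-1-[1-(phenylselanyl)ethyl]-1,2,3,6,7,7a-hexahydro-5H-inden-5-one (7aS; C1 as in 7; epimers at the selenium-bearing carbon) | C[C@]12CCC(=O)C=C1CC[C@@]2(O)C(C)[Se]c1ccccc1
F2 | step 6 | 2-(tert-butyldimethylsilyloxy)-4a,5-dimethyl-6-(trimethylsilyloxy)-3,4,4a,5,6,7,8,8a-octahydronaphthalene (stereocentres as in 9) | C[C@H]1[C@H](O[Si](C)(C)C)CC[C@H]2C=C(O[Si](C)(C)C(C)(C)C)CC[C@]12C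
F3 | step 7 | 1-(tert-butyldimethylsilyloxy)-3-(1,1-dimethoxypropan-2-ylidene)-4a,5-dimethyl-6-(trimethylsilyloxy)octahydronaphthalen-2(1H)-one (ring stereocentres as in 12; E/Z mixture) | C[C@H]1[C@H](O[Si](C)(C)C)CC[C@H]2[C@H](O[Si](C)(C)C(C)(C)C)C(=O)C(=C(C)C(OC)OC)C[C@]12C
F4 | step 7 | (E)-2-[1-(tert-butyldimethylsilyloxy)-6-hydroxy-4a,5-dimethyl-2-oxooctahydronaphthalen-3(2H)-ylidene]propanal (ring stereocentres as in 17) | C[C@H]1[C@H](O)CC[C@H]2[C@H](O[Si](C)(C)C(C)(C)C)C(=O)/C(=C(\C)C=O)C[C@]12C
F5 | step 7 | 1-(tert-butyldimethylsilyloxy)-6-hydroxy-3-[(E)-1-hydroxypropan-2-ylidene]-4a,5-dimethyloctahydronaphthalen-2(1H)-one (ring stereocentres as in 17) | C[C@H]1[C@H](O)CC[C@H]2[C@H](O[Si](C)(C)C(C)(C)C)C(=O)/C(=C(\C)CO)C[C@]12C
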